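Readings and results were generated by integration from invented constants, noise included.

- Slowness let me reckon by sums: east had reached only 25% of the substrate at 90.0 min, and the curves ran nearly straight. So I took target as proportional to the exposure E, the time-integral of the partner B concentration, with κ as the factor between them, and worked in logarithms, where yield is log κ plus log E.

| setting | south-west | east | north | amber | violet | grey | ochre | green |
|---|---|---|---|---|---|---|---|---|
| substrate | 0.20 M | 0.20 M | 0.20 M | 0.20 M | 0.20 M | 0.20 M | 0.20 M | 0.20 M (fed, over 1.5 h) |
| partner A | 0.16 M | 0.16 M | 0.16 M | 0.160 M | 0.160 M | 0.160 M | 0.160 M | 0.160 M |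
| partner B | 0.36 M | 0.50 M | 0.79 M | 0.360 M | 0.360 M (fed, over 1.5 h) | 0.360 M (in portions, 5, over 1.5 h) | 0.360 M (fed, over 1.5 h) | 0.360 M |
| temperature | 30 °C | 41 °C | 30 °C |  | 35 °C | 35 °C |  | 35 °C |
| remark | run made earlier | run made earlier | run made earlier | everything together at the start at 15 °C, warmed to 35 °C at 1.5 h | all else is in the flask from the start; the feed brings no volume worth counting | first portion at the start, last at 1.5 h | the addition at 15 °C, then warmed to 35 °C; the feed brings no volume worth counting | all else is in the flask from the start; the feed brings no volume worth counting |
| time |  |  |  | 2.5 h | 2.5 h | 2.5 h | 2.5 h | 2.5 h |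

- south-west (time / h: target / %): 0.417: 1; 0.833: 1; 1.33: 4; 1.50: 4; 2.00: 8; 2.50: 6
- east (time / min: target / %): 6.00: 2; 20.0: 4; 30.0: 7; 50.0: 17; 60.0: 16; 90.0: 25
- north (time / min: target / %): 6.00: 0; 20.0: 0; 30.0: 3; 50.0: 3; 60.0: 6; 90.0: 10

(each reading ± 1.5 percentage points)

1. the best flask by amount of target, in percent of the substrate charged; "all alike" if 1.5 percentage points covers them all (amber / violet / grey / ochre / green / all alike)
2. amount of target at the end, in percent of the substrate charged, amber
3. amount of target at the end, in percent of the substrate charged, violet
4. amount of target at the end, in percent of the substrate charged, grey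
5. amount of target at the end, in percent of the substrate charged, ochre
6. amount of target at the end, in percent of the substrate charged, green

- the analysis behind the earlier runs scatters by 1.5 percentage points, standard deviation

- At 30 °C the readings gave a κ of 0.0864 /M/h at the lower charge of partner B and 0.0844 /M/h at twice that charge, nearly equal, so I read first order in partner B.
- East gave 0.333 /M/h, which is 0.586 of a decade (a power of ten) in 11.0 degrees, or one decade per 18.8 degrees.
- So at 35 °C I reckoned κ at 0.160 /M/h, the fraction of substrate turned into target per molar hour of exposure.
- Main step alone, with partner B in from the start at 35 °C: E is 0.900 M·h, giving 14.4%.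
- Adding the feed: violet and grey lose half the dosing time of exposure, so E is 0.630 M·h, giving 10.1% each.
- Adding the cold: 1.07 decades down, κ is 0.0137 /M/h, and κ at 35 °C is ten times that. Amber then gives 6.49% and ochre 6.12%.
- Green keeps the full E, but south-west, east and north each held 0.20 M of substrate, so its order was unread. I put green between 10.1% and 14.4%.
- The forecast, reasoning that “The curves show little slowing”, named green best, with amber 6.5%, violet 10.5%, grey 10.5%, ochre 6.2% and green 11%.
- The flasks gave green as best: amber 7.94%, violet 10.6%, grey 10.3%, ochre 6.81%, green 14.7%.

    2 second intermediate → homo product (k = 0.00498 /M/min, Ea = 60.0 kJ/mol)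
    substrate + partner B → open intermediate (k = 0.235 /M/min, Ea = 76.0 kJ/mol)
    second intermediate → side product (k = 0.00242 /min, Ea = 106 kJ/mol)
    open intermediate + second intermediate → target (k = 0.0369 /M/min, Ea = 82.0 kJ/mol)
    partner B + partner A → second intermediate (k = 0.0668 /M/min, Ea = 62.0 kJ/mol)
    target ⇌ isomer of the product (K = 0.262, k = 0.0877 /min, Ea = 94.0 kJ/mol, ΔH = −86.0 kJ/mol)
    (constants at 35 °C)

- My exposure counted partner B as unspent, yet ochre ended with 26% of it. At 1.56 h in ochre, substrate had a half-life of 0.21 h by its step to open intermediate, far shorter than the 1.4 h of partner B on its way to second intermediate. At the end of ochre, open intermediate, the resting state of the substrate, held 82.9% of the charge against 6.81% as target.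
- For the neighbour of ochre with 0.14 M of partner B, κ and exposure gave 2.38%. The computed flask gave 1.51%, with 47.4% as open intermediate.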